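Assumption: germacrane numbering is used for the target's atoms in every intermediate (ring C1–C10, C11/C12/C13 on the lactone with C13 = CH2OH, C14 = methyl on C10, C15 = methyl on C4); the target is (1S,4R,5R,6S,8S,10S).

**Retrosynthetic overview**
1. Last: C13–O desilylation, C8 methacrylate, and the 4,5-oxirane by peripheral peracid attack on the E-4,5-alkene of the closed ten-membered ring.
2. Key step: the ten-membered carbocycle is closed at C7–C8 by an intramolecular NiCl2/CrCl2 coupling in which the β-iodobutenolide itself is the vinyl partner and a C8 aldehyde the acceptor (sets C8); this replaces the usual RCM or C5–C6 allylic-alcohol closure.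
3. The butenolide is grown around one linchpin carbon (C7): anti-diiodination of a C6 propargylic alcohol, then hydroxyl-guided Pd cyclocarbonylation (CO = C12) that uses only the C11–I bond and leaves C7–I.
4. C6 comes from catalyst-controlled alkynylation of a geraniol-derived E-enal with a propargyl silyl ether (C7, C11, C13); C1/C10 come from Brown (Z)-crotylboration (C8–C10, C14) of the aldehyde cut from geranyl acetate (C1–C6, C15).
5. Ring order: butenolide, then ten-membered carbocycle, then oxirane.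

**Route**

Step 1
Reactants: 1 geranyl acetate
Product: 2 6,7-epoxygeranyl acetate (racemic oxirane)
Conditions: mCPBA (1.05 equiv), CH2Cl2, 0 °C
Reagents that add atoms: mCPBA, O=C(OO)c1cccc(Cl)c1
Why: Prilezhaev epoxidation picks the electron-rich 6,7-alkene because the 2,3-alkene is deactivated by the allylic acetate, and the new stereocentre is destroyed in step 2.

Step 2
Reactants: 2 6,7-epoxygeranyl acetate
Product: 4 (2E)-3-methyl-6-oxohex-2-en-1-yl acetate, via vicinal diol 3 (not isolated)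
Conditions: H5IO6, THF/H2O, 0 °C
Reagents that add atoms: none
Why: acid-promoted epoxide hydrolysis followed by periodate glycol cleavage (Malaprade reaction) removes the terminal three carbons as acetone and leaves the E-trisubstituted alkene (future C4=C5) untouched.

Step 3
Reactants: 4 (2E)-3-methyl-6-oxohex-2-en-1-yl acetate; 5 cis-2-butene
Product: 8 (2E,6S,7S)-3,7-dimethylnona-2,8-diene-1,6-diol, via (Z)-crotyldiisopinocampheylborane 6 (not isolated), via hydroxy acetate 7 (not isolated)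
Conditions: 5, KOtBu, n-BuLi, THF, −78 → −45 °C; (+)-Ipc2BOMe, −78 °C; BF3·OEt2; then 4, −78 °C; then NaOH, H2O2, 0 → 23 °C
Reagents that add atoms: cis-2-butene (5), C/C=C\C
Why: Brown (Z)-crotylboration through a chair Zimmerman–Traxler transition state gives the syn C1–O/C10–Me pair, the (−)-α-pinene-derived Ipc groups direct attack to the Re face of the aldehyde (C1 S, C10 S), and the alkaline peroxide work-up also saponifies the primary acetate.

Step 4
Reactants: 8 (2E,6S,7S)-3,7-dimethylnona-2,8-diene-1,6-diol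
Product: 9 (2E,6S,7S)-6-hydroxy-3,7-dimethylnona-2,8-dienal
Conditions: MnO2 (activated, excess), CH2Cl2, 23 °C
Reagents that add atoms: none
Why: MnO2 oxidises only the primary allylic alcohol (future C6) with retention of the E geometry and leaves the secondary C1 alcohol alone; the hydroxy enal is used at once.

Step 5
Reactants: 9 (2E,6S,7S)-6-hydroxy-3,7-dimethylnona-2,8-dienal
Product: 10 (3S,4S,7E)-3,7-dimethyl-9-oxonona-1,7-dien-4-yl acetate
Conditions: Ac2O, pyridine, DMAP (cat.), CH2Cl2, 0 °C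
Reagents that add atoms: acetic anhydride, CC(=O)OC(C)=O
Why: DMAP-catalysed acylation installs the C1 acetate of the target early, where it also serves as the only protecting group this oxygen needs.

Step 6
Reactants: 10 (3S,4S,7E)-3,7-dimethyl-9-oxonona-1,7-dien-4-yl acetate; 11 tert-butyldimethyl(prop-2-yn-1-yloxy)silane
Product: 13 (3S,4S,7E,9R)-12-[(tert-butyldimethylsilyl)oxy]-9-hydroxy-3,7-dimethyldodeca-1,7-dien-10-yn-4-yl acetate, via methylzinc acetylide 12 (not isolated)
Conditions: 11 (3 equiv), Me2Zn (3 equiv), (S,S)-ProPhenol (20 mol %), Ph3PO (40 mol %), toluene, 4 °C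
Reagents that add atoms: tert-butyldimethyl(prop-2-yn-1-yloxy)silane (11), C#CCO[Si](C)(C)C(C)(C)C
Why: Trost ProPhenol dinuclear-zinc alkynylation of an enal, with the ligand chosen for Si-face delivery to give the 9R carbinol (target C6), brings in C7, C11 and C13 in one step; the ligand sense is confirmed by Mosher analysis on the first run.

Step 7
Reactants: 13 (3S,4S,7E,9R)-12-[(tert-butyldimethylsilyl)oxy]-9-hydroxy-3,7-dimethyldodeca-1,7-dien-10-yn-4-yl acetate
Product: 14 (3S,4S,7E,9R,10E)-12-[(tert-butyldimethylsilyl)oxy]-9-hydroxy-10,11-diiodo-3,7-dimethyldodeca-1,7,10-trien-4-yl acetate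
Conditions: I2 (1.05 equiv), CH2Cl2, 23 °C, dark
Reagents that add atoms: iodine, II
Why: electrophilic anti addition of iodine to the alkyne via an iodirenium ion gives the E-diiodide (C11–I cis to the C6 carbinol), while the two alkenes add iodine only reversibly.

Step 8
Reactants: 14 (3S,4S,7E,9R,10E)-12-[(tert-butyldimethylsilyl)oxy]-9-hydroxy-10,11-diiodo-3,7-dimethyldodeca-1,7,10-trien-4-yl acetate
Product: 15 (3S,4S,7E)-8-[(2R)-4-{[(tert-butyldimethylsilyl)oxy]methyl}-3-iodo-5-oxo-2,5-dihydrofuran-2-yl]-3,7-dimethylocta-1,7-dien-4-yl acetate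
Conditions: PdCl2(PPh3)2 (5 mol %), CO (1 atm), K2CO3 (1.5 equiv), THF, 23 °C
Reagents that add atoms: carbon monoxide, [C-]#[O+]
Why: Proposed new method: zerovalent palladium inserts into the less hindered C11–I bond cis to the C6 carbinol, CO insertion and capture of the acylpalladium by that hydroxyl close the butenolide (CO = C12), whereas an acylpalladium at C7 has no nucleophile in reach and reverts so C7–I survives; the closest known reaction is the Pd-catalysed cyclocarbonylation of (Z)-3-iodoallylic alcohols to butenolides, and C6 is not touched.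

Step 9
Reactants: 15 (3S,4S,7E)-8-[(2R)-4-{[(tert-butyldimethylsilyl)oxy]methyl}-3-iodo-5-oxo-2,5-dihydrofuran-2-yl]-3,7-dimethylocta-1,7-dien-4-yl acetate
Product: 17 (3S,4S,7E)-8-[(2R)-4-{[(tert-butyldimethylsilyl)oxy]methyl}-3-iodo-5-oxo-2,5-dihydrofuran-2-yl]-1-hydroxy-3,7-dimethyloct-7-en-4-yl acetate, via alkyl-9-BBN adduct 16 (not isolated)
Conditions: 9-BBN (1.5 equiv), THF, 0 → 23 °C; then pH 7 phosphate buffer, 30% H2O2, 0 °C
Reagents that add atoms: hydrogen peroxide, OO
Why: anti-Markovnikov hydroboration–oxidation with 9-BBN takes only the monosubstituted alkene (the trisubstituted alkene and the electron-poor iodobutenolide are far slower), and neutral peroxide oxidation spares the β-iodobutenolide and the acetate.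

Step 10
Reactants: 17 (3S,4S,7E)-8-[(2R)-4-{[(tert-butyldimethylsilyl)oxy]methyl}-3-iodo-5-oxo-2,5-dihydrofuran-2-yl]-1-hydroxy-3,7-dimethyloct-7-en-4-yl acetate
Product: 18 (3S,4S,7E)-8-[(2R)-4-{[(tert-butyldimethylsilyl)oxy]methyl}-3-iodo-5-oxo-2,5-dihydrofuran-2-yl]-3,7-dimethyl-1-oxooct-7-en-4-yl acetate
Conditions: Dess–Martin periodinane (1.2 equiv), CH2Cl2, 23 °C
Reagents that add atoms: none
Why: Dess–Martin oxidation gives the C8 aldehyde under base-free conditions, which protects the acidic, doubly allylic C6–H of the butenolide from epimerisation.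

Step 11
Reactants: 18 (3S,4S,7E)-8-[(2R)-4-{[(tert-butyldimethylsilyl)oxy]methyl}-3-iodo-5-oxo-2,5-dihydrofuran-2-yl]-3,7-dimethyl-1-oxooct-7-en-4-yl acetate
Product: 20 (1S,4E,6R,8S,10S)-1-acetoxy-13-(tert-butyldimethylsilyloxy)-8-hydroxygermacra-4,7(11)-dien-12,6-olide, via alkenylchromium dichloride 19 (not isolated)
Conditions: CrCl2 (8 equiv), NiCl2 (10 mol %), DMSO, 23 °C, 2 mM, syringe-pump addition
Reagents that add atoms: none
Why: intramolecular Nozaki–Hiyama–Kishi reaction, in which zerovalent nickel inserts into the activated C7–I bond and the derived alkenylchromium 19 adds to the C8 aldehyde at high dilution, closes the ten-membered ring and creates C8 under macrocyclic control; the sense cannot be predicted securely, so the route is written for the 8S alcohol and the 8R alcohol is still usable by the fallback.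

Step 12
Reactants: 20 (1S,4E,6R,8S,10S)-1-acetoxy-13-(tert-butyldimethylsilyloxy)-8-hydroxygermacra-4,7(11)-dien-12,6-olide
Product: 21 (1S,4R,5R,6S,8S,10S)-1-acetoxy-13-(tert-butyldimethylsilyloxy)-4,5-epoxy-8-hydroxygermacr-7(11)-en-12,6-olide
Conditions: mCPBA (1.1 equiv), CH2Cl2, 0 °C
Reagents that add atoms: mCPBA, O=C(OO)c1cccc(Cl)c1
Why: Prilezhaev epoxidation of the only electron-rich alkene, where allylic 1,3-strain with the C4 methyl holds H6 in the alkene plane and the ring chain (C7 side) covers the inner face, so the peracid attacks the outer face syn to the lactone oxygen and gives the 4R,5R (parthenolide-type) oxirane.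

Step 13
Reactants: 21 (1S,4R,5R,6S,8S,10S)-1-acetoxy-13-(tert-butyldimethylsilyloxy)-4,5-epoxy-8-hydroxygermacr-7(11)-en-12,6-olide
Product: 22 13-O-(tert-butyldimethylsilyl)glaucolide L
Conditions: methacrylic anhydride (3 equiv), Et3N, DMAP (cat.), CH2Cl2, 0 → 23 °C
Reagents that add atoms: methacrylic anhydride, C=C(C)C(=O)OC(=O)C(C)=C
Why: DMAP-catalysed acylation of the only free hydroxyl (C8) proceeds with retention, and the mild amine base at low temperature avoids β-elimination of the oxirane through the C6 position.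

Step 14
Reactants: 22 13-O-(tert-butyldimethylsilyl)glaucolide L
Product: 23 glaucolide L
Conditions: HF·pyridine, pyridine, THF, 0 °C
Reagents that add atoms: none
Why: buffered fluoride desilylation frees the primary C13 alcohol without touching the two esters, the lactone or the trisubstituted oxirane.

**Compound list**
1 | geranyl acetate, (2E)-3,7-dimethylocta-2,6-dien-1-yl acetate | CC(=O)OC/C=C(\C)CCC=C(C)C | starting material
2 | 6,7-epoxygeranyl acetate, (2E)-5-(3,3-dimethyloxiran-2-yl)-3-methylpent-2-en-1-yl acetate (racemic oxirane) | CC(=O)OC/C=C(\C)CCC1OC1(C)C | intermediate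
3 | (2E)-6,7-dihydroxy-3,7-dimethyloct-2-en-1-yl acetate (racemic, not isolated) | CC(=O)OC/C=C(\C)CCC(O)C(C)(C)O | intermediate
4 | (2E)-3-methyl-6-oxohex-2-en-1-yl acetate | CC(=O)OC/C=C(\C)CCC=O | intermediate
5 | cis-2-butene | C/C=C\C | starting material
6 | (Z)-but-2-en-1-ylbis[(1S,2R,3S,5S)-2,6,6-trimethylbicyclo[3.1.1]heptan-3-yl]borane (not isolated) | C/C=C\CB([C@H]1C[C@H]2C[C@@H]([C@@H]1C)C2(C)C)[C@H]1C[C@H]2C[C@@H]([C@@H]1C)C2(C)C | intermediate
7 | (2E,6S,7S)-6-hydroxy-3,7-dimethylnona-2,8-dien-1-yl acetate (not isolated) | C=C[C@H](C)[C@@H](O)CC/C(C)=C/COC(C)=O | intermediate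
8 | (2E,6S,7S)-3,7-dimethylnona-2,8-diene-1,6-diol | C=C[C@H](C)[C@@H](O)CC/C(C)=C/CO | intermediate
9 | (2E,6S,7S)-6-hydroxy-3,7-dimethylnona-2,8-dienal | C=C[C@H](C)[C@@H](O)CC/C(C)=C/C=O | intermediate
10 | (3S,4S,7E)-3,7-dimethyl-9-oxonona-1,7-dien-4-yl acetate | C=C[C@H](C)[C@@H](OC(C)=O)CC/C(C)=C/C=O | intermediate
11 | tert-butyldimethyl(prop-2-yn-1-yloxy)silane | C#CCO[Si](C)(C)C(C)(C)C | starting material
12 | methylzinc acetylide of 11 (not isolated) | C[Zn]C#CCO[Si](C)(C)C(C)(C)C | intermediate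
13 | (3S,4S,7E,9R)-12-[(tert-butyldimethylsilyl)oxy]-9-hydroxy-3,7-dimethyldodeca-1,7-dien-10-yn-4-yl acetate | C=C[C@H](C)[C@@H](OC(C)=O)CC/C(C)=C/[C@@H](O)C#CCO[Si](C)(C)C(C)(C)C | intermediate
14 | (3S,4S,7E,9R,10E)-12-[(tert-butyldimethylsilyl)oxy]-9-hydroxy-10,11-diiodo-3,7-dimethyldodeca-1,7,10-trien-4-yl acetate | C=C[C@H](C)[C@@H](OC(C)=O)CC/C(C)=C/[C@@H](O)/C(I)=C(\I)CO[Si](C)(C)C(C)(C)C | intermediate
15 | (3S,4S,7E)-8-[(2R)-4-{[(tert-butyldimethylsilyl)oxy]methyl}-3-iodo-5-oxo-2,5-dihydrofuran-2-yl]-3,7-dimethylocta-1,7-dien-4-yl acetate | C=C[C@H](C)[C@@H](OC(C)=O)CC/C(C)=C/[C@H]1OC(=O)C(CO[Si](C)(C)C(C)(C)C)=C1I | intermediate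
16 | 9-BBN adduct of 15, boron on C8 (not isolated) | B1(CC[C@H](C)[C@@H](OC(C)=O)CC/C(C)=C/[C@H]3OC(=O)C(CO[Si](C)(C)C(C)(C)C)=C3I)C2CCCC1CCC2 | intermediate
17 | (3S,4S,7E)-8-[(2R)-4-{[(tert-butyldimethylsilyl)oxy]methyl}-3-iodo-5-oxo-2,5-dihydrofuran-2-yl]-1-hydroxy-3,7-dimethyloct-7-en-4-yl acetate | OCC[C@H](C)[C@@H](OC(C)=O)CC/C(C)=C/[C@H]1OC(=O)C(CO[Si](C)(C)C(C)(C)C)=C1I | intermediate
18 | (3S,4S,7E)-8-[(2R)-4-{[(tert-butyldimethylsilyl)oxy]methyl}-3-iodo-5-oxo-2,5-dihydrofuran-2-yl]-3,7-dimethyl-1-oxooct-7-en-4-yl acetate | O=CC[C@H](C)[C@@H](OC(C)=O)CC/C(C)=C/[C@H]1OC(=O)C(CO[Si](C)(C)C(C)(C)C)=C1I | intermediate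
19 | alkenylchromium dichloride from 18, CrCl2 on C7 in place of iodine (not isolated) | O=CC[C@H](C)[C@@H](OC(C)=O)CC/C(C)=C/[C@H]1OC(=O)C(CO[Si](C)(C)C(C)(C)C)=C1[Cr](Cl)Cl | intermediate
20 | (1S,4E,6R,8S,10S)-1-acetoxy-13-(tert-butyldimethylsilyloxy)-8-hydroxygermacra-4,7(11)-dien-12,6-olide | O[C@H]1C[C@H](C)[C@@H](OC(C)=O)CC/C(C)=C/[C@H]2OC(=O)C(CO[Si](C)(C)C(C)(C)C)=C12 | intermediate
21 | (1S,4R,5R,6S,8S,10S)-1-acetoxy-13-(tert-butyldimethylsilyloxy)-4,5-epoxy-8-hydroxygermacr-7(11)-en-12,6-olide | O[C@H]1C[C@H](C)[C@@H](OC(C)=O)CC[C@@]2(C)O[C@@H]2[C@H]2OC(=O)C(CO[Si](C)(C)C(C)(C)C)=C12 | intermediate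
22 | 13-O-(tert-butyldimethylsilyl)glaucolide L | C=C(C)C(=O)O[C@H]1C[C@H](C)[C@@H](OC(C)=O)CC[C@@]2(C)O[C@@H]2[C@H]2OC(=O)C(CO[Si](C)(C)C(C)(C)C)=C12 | intermediate
23 | glaucolide L, (1S,4R,5R,6S,8S,10S)-1-acetoxy-4,5-epoxy-13-hydroxy-8-(methacryloyloxy)germacr-7(11)-en-12,6-olide | C=C(C)C(=O)O[C@H]1C[C@H](C)[C@@H](OC(C)=O)CC[C@@]2(C)O[C@@H]2[C@H]2OC(=O)C(CO)=C12 | target

**Totals and risk**
Total step count: 14. Longest linear sequence: 14 steps (1 to 23); 5 and 11 are used as purchased.

Steps most likely to fail: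

Step 6 (asymmetric alkynylation of a β,β-disubstituted enal with a weakly acidic alkyne; low conversion, low ee or the wrong ligand sense). The fallback sets out from 10 and comes back at 13. The lithium acetylide of 11 (n-BuLi, THF, −78 °C) is added to 10 to give the C9-epimeric carbinol mixture F1. MnO2 oxidises it to the cross-conjugated ynone F2. Midland reduction with (R)-Alpine-Borane, in which the alkynyl group acts as the small substituent, then gives the 9R carbinol 13 by reagent control.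

Step 8 (the selective mono-cyclocarbonylation of the vicinal diiodide is new; loss of iodine back to the alkyne or further reaction of the product iodide are the dangers). The fallback sets out from 10 and comes back at 15. Alkynylation of 10 with 11 under the antipodal (R,R)-ProPhenol gives the 9S carbinol F3, and ClCO2Me/pyridine converts it into the methyl carbonate F4. Pd(PPh3)4, CO (1 atm) and MeOH effect anti SN2′ alkoxycarbonylation to the axially chiral allenoate F5. Iodolactonization (I2, MeCN/H2O) then puts oxygen on C6 and iodine on C7, with chirality transfer from the axis. The whole detour inverts C6, which is why the 9S series is used, and it delivers 15.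

Step 11 (ring closure to a ten-membered ring, and the sense of induction at C8 is not predictable). The fallback sets out from 18 and comes back at 22. If the coupling gives mainly the 8R alcohol F6, this is epoxidised as in step 12 to the 8R epoxy alcohol F7. F7 is then esterified with inversion by a Mitsunobu reaction (PPh3, DIAD, methacrylic acid, toluene, 0 °C), which gives 22 directly, so either C8 epimer reaches the target.

Further compounds
F1 | step 6 | (3S,4S,7E,9RS)-12-[(tert-butyldimethylsilyl)oxy]-9-hydroxy-3,7-dimethyldodeca-1,7-dien-10-yn-4-yl acetate (mixture of 13 and its C9 epimer) | C=C[C@H](C)[C@@H](OC(C)=O)CC/C(C)=C/C(O)C#CCO[Si](C)(C)C(C)(C)C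
F2 | step 6 | (3S,4S,7E)-12-[(tert-butyldimethylsilyl)oxy]-3,7-dimethyl-9-oxododeca-1,7-dien-10-yn-4-yl acetate | C=C[C@H](C)[C@@H](OC(C)=O)CC/C(C)=C/C(=O)C#CCO[Si](C)(C)C(C)(C)C
F3 | step 8 | (3S,4S,7E,9S)-12-[(tert-butyldimethylsilyl)oxy]-9-hydroxy-3,7-dimethyldodeca-1,7-dien-10-yn-4-yl acetate (C9 epimer of 13) | C=C[C@H](C)[C@@H](OC(C)=O)CC/C(C)=C/[C@H](O)C#CCO[Si](C)(C)C(C)(C)C
F4 | step 8 | methyl carbonate of F3 at the C9 hydroxyl | C=C[C@H](C)[C@@H](OC(C)=O)CC/C(C)=C/[C@H](OC(=O)OC)C#CCO[Si](C)(C)C(C)(C)C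
F5 | step 8 | methyl (aR,5E,9S,10S)-9-acetoxy-2-{[(tert-butyldimethylsilyl)oxy]methyl}-6,10-dimethyldodeca-2,3,5,11-tetraenoate (allenoate) | C=C[C@H](C)[C@@H](OC(C)=O)CC/C(C)=C/C([H])=[C@]=C(CO[Si](C)(C)C(C)(C)C)C(=O)OC
F6 | step 11 | (1S,4E,6R,8R,10S)-1-acetoxy-13-(tert-butyldimethylsilyloxy)-8-hydroxygermacra-4,7(11)-dien-12,6-olide (C8 epimer of 20) | O[C@@H]1C[C@H](C)[C@@H](OC(C)=O)CC/C(C)=C/[C@H]2OC(=O)C(CO[Si](C)(C)C(C)(C)C)=C12
F7 | step 11 | (1S,4R,5R,6S,8R,10S)-1-acetoxy-13-(tert-butyldimethylsilyloxy)-4,5-epoxy-8-hydroxygermacr-7(11)-en-12,6-olide (C8 epimer of 21) | O[C@@H]1C[C@H](C)[C@@H](OC(C)=O)CC[C@@]2(C)O[C@@H]2[C@H]2OC(=O)C(CO[Si](C)(C)C(C)(C)C)=C12
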